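**Plan** (1H-isochromene numbering: C1H2, O2, C3, C4, C4a, C5H2, C6, C7, C8=O, C8a)
- Retrosynthesis: after removal of the two acid-labile protecting groups, the C4a–C5 and C6–C7 bonds of the carbocycle are cut together, giving the vinyl ester of the protected benzoic acid and a pyran-fused 4-hydroxycyclobutenone. The latter is traced back through O2–C3 (alkynol cyclization) and three C–C bonds to diisopropyl squarate.
- Enabling feature: C4a=C8a–C8(=O)–C7(OH)(CH3) is a ring-opened 4-hydroxy-4-methylcyclobut-2-en-1-one. Joining C4a to C7 gives a strained four-membered ring, and the C4a–C7 bond of that ring takes up the two vinyl carbons of the ester (strain release).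
- Forward order: squarate → trisubstituted hydroxycyclobutenone → 2H-pyran ring (gold, 6-endo) → carbocycle (rhodium) → global acidolysis.
- Stereochemistry: the cyclobutenol is used as the racemate because its stereocentre is erased on ring opening. C6 and C7 are both set in the key step by a chiral rhodium bisphosphine catalyst, with the cis relationship arising in the ring closure.

Key step: step 14

Assumption: the sense of induction of the rhodium/(R)-DTBM-SEGPHOS catalyst cannot be predicted with confidence and is taken to give (6S,7S); if the opposite sense is found, the (S)-ligand is used.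

Step 1
Reactants: 1 2,3,4-trimethoxy-6-methylbenzaldehyde
Product: 2 2,3,4-trihydroxy-6-methylbenzaldehyde
Conditions: BBr3 (4 equiv), CH2Cl2, −78 °C to rt; then H2O
Reagents that add atoms: none
Why: Exhaustive Lewis-acid cleavage of aryl methyl ethers should free all three phenols, so that the catechol pair and the 2-OH can then be told apart.

Step 2
Reactants: 2 2,3,4-trihydroxy-6-methylbenzaldehyde
Product: 3 4-hydroxy-6-methyl-2,2-diphenyl-1,3-benzodioxole-5-carbaldehyde
Conditions: Ph2CCl2, Ph2O, 170 °C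
Reagents that add atoms: dichlorodiphenylmethane ClC(Cl)(c1ccccc1)c1ccccc1
Why: Catechol ketalization should take the 3,4-diol because the 2-OH is held in a hydrogen bond to the formyl group.

Step 3
Reactants: 3 4-hydroxy-6-methyl-2,2-diphenyl-1,3-benzodioxole-5-carbaldehyde
Product: 4 4-methoxy-6-methyl-2,2-diphenyl-1,3-benzodioxole-5-carbaldehyde
Conditions: MeI, K2CO3, DMF, 50 °C
Reagents that add atoms: iodomethane CI
Why: Williamson O-methylation of the one remaining phenol should be clean once the catechol is masked.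

Step 4
Reactants: 4 4-methoxy-6-methyl-2,2-diphenyl-1,3-benzodioxole-5-carbaldehyde
Product: 5 4-methoxy-6-methyl-2,2-diphenyl-1,3-benzodioxole-5-carboxylic acid
Conditions: NaClO2, NaH2PO4, 2-methyl-2-butene, t-BuOH/H2O, rt
Reagents that add atoms: sodium chlorite [Na+].[O-]Cl=O
Why: Pinnick oxidation should convert the hindered, electron-rich aldehyde to the acid without touching the ketal or the ring.

Step 5
Reactants: 5 4-methoxy-6-methyl-2,2-diphenyl-1,3-benzodioxole-5-carboxylic acid
Product: 6 ethenyl 4-methoxy-6-methyl-2,2-diphenyl-1,3-benzodioxole-5-carboxylate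
Conditions: vinyl acetate (excess), [Ir(cod)Cl]2 (1 mol%), NaOAc (5 mol%), toluene, 100 °C
Reagents that add atoms: vinyl acetate C=COC(C)=O
Why: Iridium-catalysed transvinylation acts at the carboxylate oxygen and not at the shielded carbonyl carbon, so the 2,6-disubstituted acid should vinylate normally.

Step 6
Reactants: 7 tributyl(iodomethyl)stannane; 8 (4-methoxyphenyl)methanol
Product: 9 tributyl{[(4-methoxybenzyl)oxy]methyl}stannane
Conditions: NaH, THF/DMF, 0 °C to rt
Reagents that add atoms: none
Why: Williamson etherification of the primary iodide should give the tin precursor of a PMB-protected hydroxymethyl anion.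

Step 7
Reactants: 9 tributyl{[(4-methoxybenzyl)oxy]methyl}stannane; 10 3,4-di(propan-2-yloxy)cyclobut-3-ene-1,2-dione (diisopropyl squarate)
Product: 13 3-{[(4-methoxybenzyl)oxy]methyl}-4-(propan-2-yloxy)cyclobut-3-ene-1,2-dione, via alkoxymethyllithium 11 (not isolated), via squarate 1,2-adduct 12 (not isolated)
Conditions: 9, n-BuLi, THF, −78 °C; add 10, −78 °C; then (CF3CO)2O, −78 to 0 °C; aq. NaHCO3
Reagents that add atoms: water O
Why: Tin–lithium exchange, 1,2-addition to the squarate and trifluoroacetate-assisted ionization with hydrolysis of the distal enol ether (standard squarate substitution chemistry) should replace one isopropoxy group by the carbon substituent.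

Step 8
Reactants: 13 3-{[(4-methoxybenzyl)oxy]methyl}-4-(propan-2-yloxy)cyclobut-3-ene-1,2-dione
Product: 15 2-{[(4-methoxybenzyl)oxy]methyl}-4-methyl-3-(propan-2-yloxy)-4-[(trimethylsilyl)oxy]cyclobut-2-en-1-one, via tertiary alcohol 14 (not isolated)
Conditions: MeLi, THF, −78 °C; then Me3SiCl, −78 to 0 °C
Reagents that add atoms: methyllithium [Li]C; chlorotrimethylsilane C[Si](C)(C)Cl
Why: Regioselective 1,2-addition should occur at the carbonyl next to the alkoxy-bearing carbon, since the other carbonyl is a vinylogous ester; the new carbinol centre is racemic on purpose and is capped in the flask.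

Step 9
Reactants: 16 3-(trimethylsilyl)prop-2-ynal; 17 tert-butyl (triphenyl-λ5-phosphanylidene)acetate
Product: 18 tert-butyl (2E)-5-(trimethylsilyl)pent-2-en-4-ynoate
Conditions: CH2Cl2, 0 °C to rt
Reagents that add atoms: none
Why: Wittig olefination with a stabilized ylide should give the (E)-enoate, and any minor (Z)-isomer can be removed by chromatography.

Step 10
Reactants: 18 tert-butyl (2E)-5-(trimethylsilyl)pent-2-en-4-ynoate
Product: 19 tert-butyl (2E)-pent-2-en-4-ynoate
Conditions: K2CO3 (cat.), MeOH, 0 °C, short contact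
Reagents that add atoms: none
Why: Methanolysis of the alkynyl C–Si bond should be fast and leave the tert-butyl ester and the alkene geometry intact.

Step 11
Reactants: 19 tert-butyl (2E)-pent-2-en-4-ynoate; 15 2-{[(4-methoxybenzyl)oxy]methyl}-4-methyl-3-(propan-2-yloxy)-4-[(trimethylsilyl)oxy]cyclobut-2-en-1-one
Product: 22 tert-butyl (2E)-5-(4-hydroxy-2-{[(4-methoxybenzyl)oxy]methyl}-4-methyl-3-oxocyclobut-1-en-1-yl)pent-2-en-4-ynoate, via lithium acetylide 20 (not isolated), via propargylic alcohol 21 (not isolated)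
Conditions: 19, LiHMDS, THF, −78 °C; add 15, −78 °C; then 2 M aq. HCl, THF, 0 °C to rt
Reagents that add atoms: water O
Why: Acetylide 1,2-addition to the vinylogous ester carbonyl followed by acid-mediated allylic transposition and enol ether hydrolysis (Stork–Danheiser type) should move the carbonyl next to the hydroxymethyl-bearing carbon, place the alkyne next to the carbinol and remove the silyl ether.

Step 12
Reactants: 22 tert-butyl (2E)-5-(4-hydroxy-2-{[(4-methoxybenzyl)oxy]methyl}-4-methyl-3-oxocyclobut-1-en-1-yl)pent-2-en-4-ynoate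
Product: 23 tert-butyl (2E)-5-[4-hydroxy-2-(hydroxymethyl)-4-methyl-3-oxocyclobut-1-en-1-yl]pent-2-en-4-ynoate
Conditions: DDQ, CH2Cl2/pH 7 buffer, 0 °C to rt
Reagents that add atoms: none
Why: Oxidative PMB cleavage is neutral and should spare the ynenone, the tert-butyl ester and the tertiary alcohol.

Step 13
Reactants: 23 tert-butyl (2E)-5-[4-hydroxy-2-(hydroxymethyl)-4-methyl-3-oxocyclobut-1-en-1-yl]pent-2-en-4-ynoate
Product: 24 tert-butyl (2E)-3-(7-hydroxy-7-methyl-8-oxo-3-oxabicyclo[4.2.0]octa-1(6),4-dien-4-yl)prop-2-enoate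
Conditions: (Ph3P)AuNTf2 (2 mol%), CH2Cl2, rt
Reagents that add atoms: none
Why: Gold-catalysed alkynol cycloisomerization should go 6-endo-dig, because the distal alkyne carbon is the conjugate position of the ynenone and the 5-exo alternative would fuse a five-membered ring onto the cyclobutene double bond.

Step 14
Reactants: 24 tert-butyl (2E)-3-(7-hydroxy-7-methyl-8-oxo-3-oxabicyclo[4.2.0]octa-1(6),4-dien-4-yl)prop-2-enoate; 6 ethenyl 4-methoxy-6-methyl-2,2-diphenyl-1,3-benzodioxole-5-carboxylate
Product: 27 tert-butyl (2E)-3-[(6S,7S)-7-hydroxy-6-{[(4-methoxy-6-methyl-2,2-diphenyl-1,3-benzodioxol-5-yl)carbonyl]oxy}-7-methyl-8-oxo-5,6,7,8-tetrahydro-1H-isochromen-3-yl]prop-2-enoate, via alkenylrhodium species 25 (not isolated), via alkylrhodium species 26 (not isolated)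
Conditions: [Rh(OH)(cod)]2 (2.5 mol%), (R)-DTBM-SEGPHOS (6 mol%), 6 (1.5 equiv), toluene, 40 °C
Reagents that add atoms: none
Why: Proposed new method: the hydroxorhodium catalyst (rhodium in its monovalent state) should exchange with the tertiary alcohol of 24, and β-carbon elimination of the strained cyclobutenolate should cleave the bond between the carbinol carbon and the pyran ring carbon to give the achiral alkenylrhodium 25 from both enantiomers of 24; the vinyl ester 6 then inserts with carbon bonding to its CH2 terminus to give the ester-chelated α-acyloxyalkylrhodium 26, which adds to the unveiled methyl ketone and is released by protonolysis with the next molecule of 24. The closest known reaction type is the rhodium-catalysed ring opening of benzocyclobutenols by C(sp2)–C(sp3) cleavage with insertion of an alkyne or alkene and 1,2-addition to the unveiled ketone (formal [4+2] "cut and sew"), here transferred to a 4-hydroxycyclobutenone and a vinyl ester. The carbocycle closes by a 6-exo-trig 1,2-addition of the alkylrhodium carbon to the ketone carbonyl. C6 is set in the migratory insertion, where the chiral bisphosphine selects the face of the vinyl ester, and C7 is set in the ring closure through a chair-like transition state with the aroyloxy and methyl groups pseudo-equatorial and the rhodium-bound oxygen axial beside the chelating ester, which should give the cis 6-acyloxy-7-hydroxy arrangement. The step needs cleavage toward the alkenyl and not the acyl carbon (precoordination of the ring alkene and relief of the bicyclo[4.2.0] strain), insertion with rhodium on the oxygen-bearing carbon (five-membered chelate of the ester carbonyl, as in the branched-selective hydroformylation of vinyl esters, which also hinders β-hydride elimination), and closure on the methyl ketone and not on the C8 carbonyl (C8 is a doubly vinylogous ester through the pyran dienol ether, while the methyl ketone of the 1,2-dione is the stronger electrophile).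

Step 15
Reactants: 27 tert-butyl (2E)-3-[(6S,7S)-7-hydroxy-6-{[(4-methoxy-6-methyl-2,2-diphenyl-1,3-benzodioxol-5-yl)carbonyl]oxy}-7-methyl-8-oxo-5,6,7,8-tetrahydro-1H-isochromen-3-yl]prop-2-enoate
Product: 28 (2E)-3-[(6S,7S)-6-[(3,4-dihydroxy-2-methoxy-6-methylbenzoyl)oxy]-7-hydroxy-7-methyl-8-oxo-5,6,7,8-tetrahydro-1H-isochromen-3-yl]prop-2-enoic acid
Conditions: CF3CO2H/CH2Cl2/H2O/anisole, 0 °C to rt
Reagents that add atoms: none
Why: Acidolysis should remove the tert-butyl ester and the diphenylmethylene ketal in one operation, and acid avoids the base-induced loss of the C6 carboxylate (γ-deprotonation at C5 and elimination) to which the product is prone.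

**Compound list**
1 | 2,3,4-trimethoxy-6-methylbenzaldehyde | O=Cc1c(C)cc(OC)c(OC)c1OC | starting material
2 | 2,3,4-trihydroxy-6-methylbenzaldehyde | O=Cc1c(C)cc(O)c(O)c1O | intermediate
3 | 4-hydroxy-6-methyl-2,2-diphenyl-1,3-benzodioxole-5-carbaldehyde | O=Cc1c(C)cc2OC(c3ccccc3)(c3ccccc3)Oc2c1O | intermediate
4 | 4-methoxy-6-methyl-2,2-diphenyl-1,3-benzodioxole-5-carbaldehyde | O=Cc1c(C)cc2OC(c3ccccc3)(c3ccccc3)Oc2c1OC | intermediate
5 | 4-methoxy-6-methyl-2,2-diphenyl-1,3-benzodioxole-5-carboxylic acid | OC(=O)c1c(C)cc2OC(c3ccccc3)(c3ccccc3)Oc2c1OC | intermediate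
6 | ethenyl 4-methoxy-6-methyl-2,2-diphenyl-1,3-benzodioxole-5-carboxylate | C=COC(=O)c1c(C)cc2OC(c3ccccc3)(c3ccccc3)Oc2c1OC | intermediate
7 | tributyl(iodomethyl)stannane | CCCC[Sn](CCCC)(CCCC)CI | starting material
8 | (4-methoxyphenyl)methanol | COc1ccc(CO)cc1 | starting material
9 | tributyl{[(4-methoxybenzyl)oxy]methyl}stannane | CCCC[Sn](CCCC)(CCCC)COCc1ccc(OC)cc1 | intermediate
10 | 3,4-di(propan-2-yloxy)cyclobut-3-ene-1,2-dione (diisopropyl squarate) | CC(C)OC1=C(OC(C)C)C(=O)C1=O | starting material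
11 | {[(4-methoxybenzyl)oxy]methyl}lithium | [Li]COCc1ccc(OC)cc1 | intermediate
12 | 4-hydroxy-4-{[(4-methoxybenzyl)oxy]methyl}-2,3-di(propan-2-yloxy)cyclobut-2-en-1-one (racemic; present as its lithium alkoxide) | CC(C)OC1=C(OC(C)C)C(O)(COCc2ccc(OC)cc2)C1=O | intermediate
13 | 3-{[(4-methoxybenzyl)oxy]methyl}-4-(propan-2-yloxy)cyclobut-3-ene-1,2-dione | CC(C)OC1=C(COCc2ccc(OC)cc2)C(=O)C1=O | intermediate
14 | 4-hydroxy-2-{[(4-methoxybenzyl)oxy]methyl}-4-methyl-3-(propan-2-yloxy)cyclobut-2-en-1-one (racemic; present as its lithium alkoxide) | CC(C)OC1=C(COCc2ccc(OC)cc2)C(=O)C1(C)O | intermediate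
15 | 2-{[(4-methoxybenzyl)oxy]methyl}-4-methyl-3-(propan-2-yloxy)-4-[(trimethylsilyl)oxy]cyclobut-2-en-1-one (racemic) | CC(C)OC1=C(COCc2ccc(OC)cc2)C(=O)C1(C)O[Si](C)(C)C | intermediate
16 | 3-(trimethylsilyl)prop-2-ynal | C[Si](C)(C)C#CC=O | starting material
17 | tert-butyl (triphenyl-λ5-phosphanylidene)acetate | CC(C)(C)OC(=O)C=P(c1ccccc1)(c1ccccc1)c1ccccc1 | starting material
18 | tert-butyl (2E)-5-(trimethylsilyl)pent-2-en-4-ynoate | CC(C)(C)OC(=O)/C=C/C#C[Si](C)(C)C | intermediate
19 | tert-butyl (2E)-pent-2-en-4-ynoate | C#C/C=C/C(=O)OC(C)(C)C | intermediate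
20 | tert-butyl (2E)-5-lithiopent-2-en-4-ynoate | [Li]C#C/C=C/C(=O)OC(C)(C)C | intermediate
21 | tert-butyl (2E)-5-{1-hydroxy-2-{[(4-methoxybenzyl)oxy]methyl}-4-methyl-3-(propan-2-yloxy)-4-[(trimethylsilyl)oxy]cyclobut-2-en-1-yl}pent-2-en-4-ynoate (diastereomer mixture; present as its lithium alkoxide) | CC(C)OC1=C(COCc2ccc(OC)cc2)C(O)(C#C/C=C/C(=O)OC(C)(C)C)C1(C)O[Si](C)(C)C | intermediate
22 | tert-butyl (2E)-5-(4-hydroxy-2-{[(4-methoxybenzyl)oxy]methyl}-4-methyl-3-oxocyclobut-1-en-1-yl)pent-2-en-4-ynoate (racemic) | CC1(O)C(C#C/C=C/C(=O)OC(C)(C)C)=C(COCc2ccc(OC)cc2)C1=O | intermediate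
23 | tert-butyl (2E)-5-[4-hydroxy-2-(hydroxymethyl)-4-methyl-3-oxocyclobut-1-en-1-yl]pent-2-en-4-ynoate (racemic) | CC1(O)C(C#C/C=C/C(=O)OC(C)(C)C)=C(CO)C1=O | intermediate
24 | tert-butyl (2E)-3-(7-hydroxy-7-methyl-8-oxo-3-oxabicyclo[4.2.0]octa-1(6),4-dien-4-yl)prop-2-enoate (racemic) | CC1(O)C(=O)C2=C1C=C(/C=C/C(=O)OC(C)(C)C)OC2 | intermediate
25 | {6-[(1E)-3-tert-butoxy-3-oxoprop-1-en-1-yl]-3-(2-oxopropanoyl)-2H-pyran-4-yl}rhodium (bisphosphine ligand omitted) | CC(=O)C(=O)C1=C([Rh])C=C(/C=C/C(=O)OC(C)(C)C)OC1 | intermediate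
26 | {(1R)-2-{6-[(1E)-3-tert-butoxy-3-oxoprop-1-en-1-yl]-3-(2-oxopropanoyl)-2H-pyran-4-yl}-1-{[(4-methoxy-6-methyl-2,2-diphenyl-1,3-benzodioxol-5-yl)carbonyl]oxy}ethyl}rhodium (bisphosphine ligand omitted) | COc1c3OC(c4ccccc4)(c4ccccc4)Oc3cc(C)c1C(=O)O[C@H]([Rh])CC1=C(C(=O)C(C)=O)COC(/C=C/C(=O)OC(C)(C)C)=C1 | intermediate
27 | tert-butyl (2E)-3-[(6S,7S)-7-hydroxy-6-{[(4-methoxy-6-methyl-2,2-diphenyl-1,3-benzodioxol-5-yl)carbonyl]oxy}-7-methyl-8-oxo-5,6,7,8-tetrahydro-1H-isochromen-3-yl]prop-2-enoate | COc1c3OC(c4ccccc4)(c4ccccc4)Oc3cc(C)c1C(=O)O[C@H]1CC2=C(COC(/C=C/C(=O)OC(C)(C)C)=C2)C(=O)[C@@]1(C)O | intermediate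
28 | (2E)-3-[(6S,7S)-6-[(3,4-dihydroxy-2-methoxy-6-methylbenzoyl)oxy]-7-hydroxy-7-methyl-8-oxo-5,6,7,8-tetrahydro-1H-isochromen-3-yl]prop-2-enoic acid | COc1c(O)c(O)cc(C)c1C(=O)O[C@H]1CC2=C(COC(/C=C/C(=O)O)=C2)C(=O)[C@@]1(C)O | target

**Step count:** 15 steps in total. The longest linear sequence is 8 steps (6, 7, 8, 11, 12, 13, 14, 15).

**Steps most likely to fail**

1. Step 14 (proposed new method). What may go wrong:
   - β-carbon elimination toward the acyl carbon instead of the alkenyl carbon;
   - protonolysis of the alkenylrhodium before the vinyl ester inserts, giving only ring-opened diketone;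
   - insertion with the opposite regiochemistry followed by loss of the carboxylate;
   - closure to the trans diastereomer, or poor facial selectivity in the insertion.

2. Step 13. What may go wrong: the strain of the cyclobutene-fused 2H-pyran may slow the closure, or 24 may ring-open or oligomerize under the Lewis-acidic gold catalyst.

   Fallback, setting out from 22 and returning at 27, with the order of ring formation reversed. The rhodium annulation of step 14 is run on 22 with 6; the internal alkyne must then stay a spectator. This would give tert-butyl (2E)-5-[(4S,5S)-5-hydroxy-2-{[(4-methoxybenzyl)oxy]methyl}-4-{[(4-methoxy-6-methyl-2,2-diphenyl-1,3-benzodioxol-5-yl)carbonyl]oxy}-5-methyl-6-oxocyclohex-1-en-1-yl]pent-2-en-4-ynoate F1. DDQ then frees the alcohol tert-butyl (2E)-5-[(4S,5S)-5-hydroxy-2-(hydroxymethyl)-4-{[(4-methoxy-6-methyl-2,2-diphenyl-1,3-benzodioxol-5-yl)carbonyl]oxy}-5-methyl-6-oxocyclohex-1-en-1-yl]pent-2-en-4-ynoate F2. Gold-catalysed 6-endo cyclization onto the now unstrained cyclohexenone closes the pyran to 27.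

3. Step 11. What may go wrong: the lithium acetylide carries its own Michael acceptor and may add to itself before it reaches the hindered vinylogous ester carbonyl, and partial loss of the tert-butyl ester is possible in the acid step.

   Fallback, setting out from 15 and returning at 22, with the enoate introduced after the cyclobutenone chemistry. Ethynylmagnesium bromide in THF adds to 15 to give 1-ethynyl-2-{[(4-methoxybenzyl)oxy]methyl}-4-methyl-3-(propan-2-yloxy)-4-[(trimethylsilyl)oxy]cyclobut-2-en-1-ol F3. Aqueous HCl transposes it to 3-ethynyl-4-hydroxy-2-{[(4-methoxybenzyl)oxy]methyl}-4-methylcyclobut-2-en-1-one F4. Sonogashira coupling with tert-butyl (2E)-3-iodoprop-2-enoate (Pd(PPh3)2Cl2, CuI, Et3N) then gives 22.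

Further compounds
F1 | step 13 | tert-butyl (2E)-5-[(4S,5S)-5-hydroxy-2-{[(4-methoxybenzyl)oxy]methyl}-4-{[(4-methoxy-6-methyl-2,2-diphenyl-1,3-benzodioxol-5-yl)carbonyl]oxy}-5-methyl-6-oxocyclohex-1-en-1-yl]pent-2-en-4-ynoate | COc1c3OC(c4ccccc4)(c4ccccc4)Oc3cc(C)c1C(=O)O[C@H]1CC(C#C/C=C/C(=O)OC(C)(C)C)=C(COCc2ccc(OC)cc2)C(=O)[C@@]1(C)O
F2 | step 13 | tert-butyl (2E)-5-[(4S,5S)-5-hydroxy-2-(hydroxymethyl)-4-{[(4-methoxy-6-methyl-2,2-diphenyl-1,3-benzodioxol-5-yl)carbonyl]oxy}-5-methyl-6-oxocyclohex-1-en-1-yl]pent-2-en-4-ynoate | COc1c3OC(c4ccccc4)(c4ccccc4)Oc3cc(C)c1C(=O)O[C@H]1CC(C#C/C=C/C(=O)OC(C)(C)C)=C(CO)C(=O)[C@@]1(C)O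
F3 | step 11 | 1-ethynyl-2-{[(4-methoxybenzyl)oxy]methyl}-4-methyl-3-(propan-2-yloxy)-4-[(trimethylsilyl)oxy]cyclobut-2-en-1-ol | CC(C)OC1=C(COCc2ccc(OC)cc2)C(O)(C#C)C1(C)O[Si](C)(C)C
F4 | step 11 | 3-ethynyl-4-hydroxy-2-{[(4-methoxybenzyl)oxy]methyl}-4-methylcyclobut-2-en-1-one | CC1(O)C(C#C)=C(COCc2ccc(OC)cc2)C1=O
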